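Ring A is disconnected at C3–C4 and C1–C2, back to methacrolein and a 2-silyloxybutadiene with nitrogen on its terminus. The cycloaddition exploits the substitution pattern at quaternary C3 of ring A (methyl, the prenyl CH2, ring neighbours C2 and C4, oxygen at C6 across the ring): one operation closes ring A, makes both bonds and sets C3, the only stereocentre. The diene nitrogen is carried as a benzyl methyl carbamate, which, unlike a free dialkylamino group, tolerates the chromium Lewis acid and reacts only slowly without it. Afterwards C1 is acylated before C2 and C4 are oxidised, so that ring A is never symmetric, and ring B is attached last.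

Key step: step 4

Assumption: the (S,S)-configured chromium salen complex is taken to deliver the (S)-aldehyde 9; if the first run shows the opposite sense of induction, the (R,R)-complex is used and nothing else changes.

Remark: ring A is numbered C1 (hexanoyl), C2 (OH), C3 (quaternary), C4 (OH), C5 (methylene bridge), C6 (ketone); ring B is the aromatic ring; enolised di- and tricarbonyl compounds are drawn as one tautomer; TBS = tert-butyldimethylsilyl.

Step 1
Reactants: 1 (E)-4-methoxybut-3-en-2-one; 2 benzylamine
Product: 3 (Z)-4-(benzylamino)but-3-en-2-one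
Conditions: CH2Cl2, 0 °C to rt
Reagents that add atoms: none
Why: Addition–elimination of the amine at the β-carbon of the vinylogous ester (amine exchange) should give the vinylogous amide, held in the Z form by an N–H···O hydrogen bond.

Step 2
Reactants: 3 (Z)-4-(benzylamino)but-3-en-2-one
Product: 4 methyl benzyl[(1E)-3-oxobut-1-en-1-yl]carbamate
Conditions: NaN(SiMe3)2, THF, −78 °C; ClCO2Me, −78 to 0 °C
Reagents that add atoms: methyl chloroformate, COC(Cl)=O
Why: The sodium salt of the vinylogous amide should be acylated on nitrogen by the chloroformate (carbamate formation), and the vinylogous imide, no longer hydrogen-bonded, should settle in the E geometry.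

Step 3
Reactants: 4 methyl benzyl[(1E)-3-oxobut-1-en-1-yl]carbamate
Product: 5 methyl benzyl[(1E)-3-(tert-butyldimethylsilyloxy)buta-1,3-dien-1-yl]carbamate
Conditions: KN(SiMe3)2, THF, −78 °C; TBSCl, −78 °C to rt
Reagents that add atoms: tert-butyldimethylsilyl chloride, CC(C)(C)[Si](C)(C)Cl
Why: Kinetic deprotonation of the methyl ketone and O-silylation of the potassium enolate (silyl enol ether formation) should give the 2-silyloxy diene and leave the E enamide double bond untouched.

Step 4
Reactants: 5 methyl benzyl[(1E)-3-(tert-butyldimethylsilyloxy)buta-1,3-dien-1-yl]carbamate; 6 methacrolein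
Product: 9 (S)-1-methyl-4-oxocyclohex-2-ene-1-carbaldehyde, via cycloadduct 7 (not isolated), via keto carbamate 8 (not isolated)
Conditions: (S,S)-[Cr(salen)]SbF6 (5 mol %; salen = dianion of N,N'-bis(3,5-di-tert-butylsalicylidene)cyclohexane-1,2-diamine), 4 Å molecular sieves, CH2Cl2, −40 °C; then 48% aq. HF, MeCN, 0 °C to rt
Reagents that add atoms: none
Why: The cationic trivalent chromium centre binds the aldehyde oxygen of 6, and the diene adds in a concerted, asynchronous endo Diels–Alder reaction in which its CH2 terminus bonds to the β-carbon (C1–C2) and its nitrogen-bearing terminus to the α-carbon (C3–C4). The closest known reaction type is the chromium salen-catalysed enantioselective cycloaddition of 1-carbamato-3-silyloxybutadienes with α-substituted acroleins. Ring A closes as a six-membered carbocycle in the intermolecular [4+2] mode, both bonds being formed in the same step. C3 is controlled by the salen ligand, which leaves one enantioface of the bound methacrolein open, while the C4 centre fixed by the endo rule disappears again on elimination. The step needs regioselectivity, which the joint push of the nitrogen and the silyloxy oxygen toward the unsubstituted diene terminus secures, and a negligible racemic background reaction, which the electron-poor carbamate nitrogen secures. HF then cleaves the silyl enol ether to ketone 8, which loses methyl benzylcarbamate by β-elimination to give the enone, whose quaternary C3 carries no hydrogen and cannot epimerise.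

Step 5
Reactants: 9 (S)-1-methyl-4-oxocyclohex-2-ene-1-carbaldehyde
Product: 11 (R)-2-(1-methyl-4-oxocyclohex-2-en-1-yl)acetaldehyde, via enol ether 10 (not isolated)
Conditions: Ph3P(CH2OMe)Cl, KN(SiMe3)2, THF, 0 °C; 9, −78 to −20 °C; then 1 M HCl, THF, 0 °C to rt
Reagents that add atoms: (methoxymethyl)triphenylphosphonium chloride, COC[P+](c1ccccc1)(c1ccccc1)c1ccccc1.[Cl-]; water, O
Why: Wittig olefination with the methoxymethylene ylide at low temperature should take the aldehyde in preference to the less electrophilic conjugated ketone, and acid hydrolysis of the enol ether then releases the homologous aldehyde without involving C3.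

Step 6
Reactants: 11 (R)-2-(1-methyl-4-oxocyclohex-2-en-1-yl)acetaldehyde
Product: 12 (R)-4-methyl-4-(3-methylbut-2-en-1-yl)cyclohex-2-en-1-one
Conditions: i-PrPPh3I, n-BuLi, THF, 0 °C; 11, −78 to 0 °C
Reagents that add atoms: isopropyltriphenylphosphonium iodide, CC(C)[P+](c1ccccc1)(c1ccccc1)c1ccccc1.[I-]
Why: Wittig olefination of the unhindered aldehyde with the isopropylidene ylide should outrun attack on the enone at low temperature and gives the trisubstituted prenyl double bond, for which no E/Z question arises.

Step 7
Reactants: 12 (R)-4-methyl-4-(3-methylbut-2-en-1-yl)cyclohex-2-en-1-one; 13 hexanoyl chloride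
Product: 14 (4S)-6-hexanoyl-4-methyl-4-(3-methylbut-2-en-1-yl)cyclohex-2-en-1-one (enolised β-diketone)
Conditions: LiN(SiMe3)2 (2.2 equiv), toluene/THF, −78 °C; 13, −78 to 0 °C; aq. NH4Cl
Reagents that add atoms: none
Why: Because the γ-position is quaternary, the amide base can only form the cross-conjugated α′-enolate at C1, and its C-acylation by the acid chloride in toluene (crossed Claisen-type acylation) should give the β-diketone, which the second equivalent of base keeps as its enolate.

Step 8
Reactants: 14 (4S)-6-hexanoyl-4-methyl-4-(3-methylbut-2-en-1-yl)cyclohex-2-en-1-one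
Product: 15 (4R)-2-hexanoyl-4-methyl-4-(3-methylbut-2-en-1-yl)cyclohexa-2,5-dien-1-one
Conditions: DDQ (1.2 equiv), 1,4-dioxane, rt
Reagents that add atoms: none
Why: DDQ dehydrogenation of the enolised β-diketone (hydride abstraction from C2, the only allylic C–H of the enol, then loss of a proton) should give the 2-acyl cross-conjugated dienone, which stays chiral because the acyl group marks C1.

Step 9
Reactants: 15 (4R)-2-hexanoyl-4-methyl-4-(3-methylbut-2-en-1-yl)cyclohexa-2,5-dien-1-one
Product: 16 1-hexanoyl-6-methyl-6-(3-methylbut-2-en-1-yl)-4,8-dioxatricyclo[5.1.0.0^3,5]octan-2-one (the C1–C2 and C4–C5 bis-epoxide of 15, epoxide diastereomers, quaternary carbon unchanged)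
Conditions: t-BuOOH (decane, 3 equiv), DBU, CH2Cl2, 0 °C to rt
Reagents that add atoms: tert-butyl hydroperoxide, CC(C)(C)OO
Why: Nucleophilic (Weitz–Scheffer) epoxidation by the tert-butylperoxide anion should attack both β-carbons, C2 and C4, of the dienone and spare the electron-rich prenyl alkene, and the epoxide configurations do not matter because all four epoxide carbons lose their stereochemistry in step 10.

Step 10
Reactants: 16 bis-epoxide of 15
Product: 17 (4R)-2-hexanoyl-3,5-dihydroxy-4-methyl-4-(3-methylbut-2-en-1-yl)cyclohexa-2,5-dien-1-one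
Conditions: Pd(PPh3)4 (5 mol %), 1,2-bis(diphenylphosphino)ethane (5 mol %), toluene, 80 °C
Reagents that add atoms: none
Why: Zerovalent palladium isomerises α,β-epoxy ketones to β-diketones by opening the Cα–O bond and shifting the Cβ hydrogen, so that applied to both epoxides it should turn C2 and C4 into carbonyl carbons and give the enolised trione without touching C3.

Step 11
Reactants: 18 phloroglucinol; 19 butanoyl chloride
Product: 20 1-(2,4,6-trihydroxyphenyl)butan-1-one
Conditions: AlCl3, nitrobenzene/CH2Cl2, 0 to 40 °C; then aq. HCl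
Reagents that add atoms: none
Why: Friedel–Crafts acylation of the highly activated, threefold symmetric arene should stop at the mono-ketone because the acyl group deactivates the ring.

Step 12
Reactants: 20 1-(2,4,6-trihydroxyphenyl)butan-1-one
Product: 21 1-(2,6-dihydroxy-4-methoxyphenyl)butan-1-one
Conditions: Me2SO4 (1.0 equiv), K2CO3, acetone, reflux
Reagents that add atoms: dimethyl sulfate, COS(=O)(=O)OC
Why: Williamson O-methylation with one equivalent of dimethyl sulfate should go to the 4-hydroxyl, which is the most acidic and the only one not engaged in a hydrogen bond to the ketone.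

Step 13
Reactants: 21 1-(2,6-dihydroxy-4-methoxyphenyl)butan-1-one
Product: 22 1-{3-[(dimethylamino)methyl]-2,6-dihydroxy-4-methoxyphenyl}butan-1-one
Conditions: 37% aq. CH2O (1.0 equiv), 40% aq. Me2NH, EtOH, 0 °C to rt
Reagents that add atoms: formaldehyde, C=O; dimethylamine, CNC
Why: Mannich aminomethylation of the electron-rich phenol should occur at C3 or the equivalent C5, the only free ring positions, and one equivalent of the iminium partner limits it to one of them.

Step 14
Reactants: 17 (4R)-2-hexanoyl-3,5-dihydroxy-4-methyl-4-(3-methylbut-2-en-1-yl)cyclohexa-2,5-dien-1-one; 22 1-{3-[(dimethylamino)methyl]-2,6-dihydroxy-4-methoxyphenyl}butan-1-one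
Product: 24 (4R)-6-[(3-butanoyl-2,4-dihydroxy-6-methoxyphenyl)methyl]-2-hexanoyl-3,5-dihydroxy-4-methyl-4-(3-methylbut-2-en-1-yl)cyclohexa-2,5-dien-1-one, via quinone methide 23 (not isolated)
Conditions: 1,4-dioxane, 90 °C, N2, slow addition of 22 to 17
Reagents that add atoms: none
Why: On heating, the phenolic Mannich base should lose dimethylamine to give an ortho-quinone methide, which the enolised trione traps at C5, its only nucleophilic carbon that still bears hydrogen (Michael addition), so that the methylene bridge forms without touching C3.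

Compound list
1 | (E)-4-methoxybut-3-en-2-one | CO/C=C/C(C)=O | starting material
2 | benzylamine | NCc1ccccc1 | starting material
3 | (Z)-4-(benzylamino)but-3-en-2-one | CC(=O)/C=C\NCc1ccccc1 | intermediate
4 | methyl benzyl[(1E)-3-oxobut-1-en-1-yl]carbamate | CC(=O)/C=C/N(Cc1ccccc1)C(=O)OC | intermediate
5 | methyl benzyl[(1E)-3-(tert-butyldimethylsilyloxy)buta-1,3-dien-1-yl]carbamate | COC(=O)N(Cc1ccccc1)/C=C/C(=C)O[Si](C)(C)C(C)(C)C | intermediate
6 | methacrolein | CC(=C)C=O | starting material
7 | methyl benzyl[(1R,6S)-3-(tert-butyldimethylsilyloxy)-6-formyl-6-methylcyclohex-2-en-1-yl]carbamate (endo cycloadduct) | CC(C)(C)[Si](C)(C)OC1=C[C@@H](N(Cc2ccccc2)C(=O)OC)[C@@](C)(C=O)CC1 | intermediate (not isolated)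
8 | methyl benzyl[(1R,2S)-2-formyl-2-methyl-5-oxocyclohexyl]carbamate | O=C1C[C@@H](N(Cc2ccccc2)C(=O)OC)[C@@](C)(C=O)CC1 | intermediate (not isolated)
9 | (S)-1-methyl-4-oxocyclohex-2-ene-1-carbaldehyde | O=C[C@]1(C)C=CC(=O)CC1 | intermediate
10 | (S)-4-(2-methoxyethenyl)-4-methylcyclohex-2-en-1-one (E/Z mixture) | COC=C[C@]1(C)C=CC(=O)CC1 | intermediate (not isolated)
11 | (R)-2-(1-methyl-4-oxocyclohex-2-en-1-yl)acetaldehyde | O=CC[C@]1(C)C=CC(=O)CC1 | intermediate
12 | (R)-4-methyl-4-(3-methylbut-2-en-1-yl)cyclohex-2-en-1-one | CC(C)=CC[C@]1(C)C=CC(=O)CC1 | intermediate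
13 | hexanoyl chloride | CCCCCC(Cl)=O | starting material
14 | (4S)-6-hexanoyl-4-methyl-4-(3-methylbut-2-en-1-yl)cyclohex-2-en-1-one, drawn as its ring enol | CCCCCC(=O)C1=C(O)C=C[C@@](C)(CC=C(C)C)C1 | intermediate
15 | (4R)-2-hexanoyl-4-methyl-4-(3-methylbut-2-en-1-yl)cyclohexa-2,5-dien-1-one | CCCCCC(=O)C1=C[C@](C)(CC=C(C)C)C=CC1=O | intermediate
16 | 1-hexanoyl-6-methyl-6-(3-methylbut-2-en-1-yl)-4,8-dioxatricyclo[5.1.0.0^3,5]octan-2-one (bis-epoxide of 15, epoxide diastereomers, quaternary carbon as in 15) | CCCCCC(=O)C12OC1[C@](C)(CC=C(C)C)C1OC1C2=O | intermediate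
17 | (4R)-2-hexanoyl-3,5-dihydroxy-4-methyl-4-(3-methylbut-2-en-1-yl)cyclohexa-2,5-dien-1-one | CCCCCC(=O)C1=C(O)[C@](C)(CC=C(C)C)C(O)=CC1=O | intermediate
18 | phloroglucinol | Oc1cc(O)cc(O)c1 | starting material
19 | butanoyl chloride | CCCC(Cl)=O | starting material
20 | 1-(2,4,6-trihydroxyphenyl)butan-1-one | CCCC(=O)c1c(O)cc(O)cc1O | intermediate
21 | 1-(2,6-dihydroxy-4-methoxyphenyl)butan-1-one | CCCC(=O)c1c(O)cc(OC)cc1O | intermediate
22 | 1-{3-[(dimethylamino)methyl]-2,6-dihydroxy-4-methoxyphenyl}butan-1-one | CCCC(=O)c1c(O)cc(OC)c(CN(C)C)c1O | intermediate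
23 | 2-butanoyl-3-hydroxy-5-methoxy-6-methylidenecyclohexa-2,4-dien-1-one (ortho-quinone methide) | CCCC(=O)C1=C(O)C=C(OC)C(=C)C1=O | intermediate (not isolated)
24 | (4R)-6-[(3-butanoyl-2,4-dihydroxy-6-methoxyphenyl)methyl]-2-hexanoyl-3,5-dihydroxy-4-methyl-4-(3-methylbut-2-en-1-yl)cyclohexa-2,5-dien-1-one | CCCCCC(=O)C1=C(O)[C@](C)(CC=C(C)C)C(O)=C(Cc2c(OC)cc(O)c(C(=O)CCC)c2O)C1=O | target

Total step count: 14. Longest linear sequence: 11 steps (steps 1 to 10, then step 14); steps 11 to 13 make the ring B partner.

Steps most likely to fail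

Step 10. The epoxide that carries two acyl groups on one carbon may be deoxygenated or cleaved by the palladium–phosphine system, or the chelating trione may bind the catalyst so that only one epoxide rearranges. The fallback sets out from 16 and comes back at 17. Reductive opening of both Cα–O bonds with SmI2 in THF/MeOH at −90 °C should give 2-hexanoyl-3,5-dihydroxy-4-methyl-4-(3-methylbut-2-en-1-yl)cyclohexan-1-one F1. Oxidation of its two secondary alcohols with 1,1,1-triacetoxy-1,1-dihydro-1,2-benziodoxol-3(1H)-one (NaHCO3, CH2Cl2, rt) then gives 17.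

Step 9. The peroxide anion may attack a carbonyl of the non-enolisable diacyl epoxide (retro-Claisen or Baeyer–Villiger-type cleavage) while the hindered C4=C5 enone is still being epoxidised. The fallback sets out from 12 and comes back at 16, and it stages the two epoxidations. H2O2/NaOH in MeOH at 0 °C should convert the plain enone into 5-methyl-5-(3-methylbut-2-en-1-yl)-7-oxabicyclo[4.1.0]heptan-2-one F2. Acylation with 13 under the conditions of step 7 gives 3-hexanoyl-5-methyl-5-(3-methylbut-2-en-1-yl)-7-oxabicyclo[4.1.0]heptan-2-one F3. DDQ under the conditions of step 8 gives 3-hexanoyl-5-methyl-5-(3-methylbut-2-en-1-yl)-7-oxabicyclo[4.1.0]hept-3-en-2-one F4. Only the very electrophilic C1=C2 bond then needs a brief treatment with one equivalent of t-BuOOH and catalytic DBU at −20 °C to reach 16.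

Step 4. Enantioface discrimination may be insufficient, turnover may be slow because the carbamate carbonyl competes for the chromium centre, or the carbamate may leave sluggishly under acid. The fallback sets out from 6 and comes back at 9, and it replaces Lewis acid catalysis by hydrogen-bond catalysis with the more reactive amine diene. Purchased (E)-4-(dimethylamino)but-3-en-2-one (CN(C)/C=C/C(C)=O) is O-silylated with KN(SiMe3)2 and TBSCl in THF at −78 °C to (E)-1-(dimethylamino)-3-(tert-butyldimethylsilyloxy)buta-1,3-diene F5. This diene should add to 6 in toluene at −80 °C in the presence of α,α,α′,α′-tetra(1-naphthyl)-2,2-dimethyl-1,3-dioxolane-4,5-dimethanol (the enantiomer that leads to the S product), whose hydroxyl group activates the aldehyde by hydrogen bonding, to give (1S,2R)-2-(dimethylamino)-1-methyl-4-(tert-butyldimethylsilyloxy)cyclohex-3-ene-1-carbaldehyde F6. Dilute HCl in THF at 0 °C then removes the silyl group and dimethylamine and gives 9.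

Further compounds
F1 | step 10 | 2-hexanoyl-3,5-dihydroxy-4-methyl-4-(3-methylbut-2-en-1-yl)cyclohexan-1-one (carbinol diastereomers, quaternary carbon as in 16) | CCCCCC(=O)C1C(O)[C@](C)(CC=C(C)C)C(O)CC1=O
F2 | step 9 | 5-methyl-5-(3-methylbut-2-en-1-yl)-7-oxabicyclo[4.1.0]heptan-2-one (epoxide diastereomers, quaternary carbon as in 12) | O=C1CC[C@](C)(CC=C(C)C)C2OC12
F3 | step 9 | 3-hexanoyl-5-methyl-5-(3-methylbut-2-en-1-yl)-7-oxabicyclo[4.1.0]heptan-2-one (enolised β-diketone, epoxide diastereomers) | CCCCCC(=O)C1C[C@](C)(CC=C(C)C)C2OC2C1=O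
F4 | step 9 | 3-hexanoyl-5-methyl-5-(3-methylbut-2-en-1-yl)-7-oxabicyclo[4.1.0]hept-3-en-2-one (epoxide diastereomers) | CCCCCC(=O)C1=C[C@](C)(CC=C(C)C)C2OC2C1=O
F5 | step 4 | (E)-1-(dimethylamino)-3-(tert-butyldimethylsilyloxy)buta-1,3-diene | CN(C)/C=C/C(=C)O[Si](C)(C)C(C)(C)C
F6 | step 4 | (1S,2R)-2-(dimethylamino)-1-methyl-4-(tert-butyldimethylsilyloxy)cyclohex-3-ene-1-carbaldehyde | CC(C)(C)[Si](C)(C)OC1=C[C@@H](N(C)C)[C@@](C)(C=O)CC1
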